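**Retrosynthetic overview**
- The target comes from radical removal of a temporary C4 hydroxyl on the bicyclic core; that carbinol is the only bought stereocenter and it is deleted last.
- The cyclopentane and isoxazolidine rings form together in one intramolecular nitrone–alkene [3+2] cycloaddition. The tether gives the cis fusion, the Z-alkene gives the C3/C3a relationship, and the C4 carbinol selects the face.
- The nitrone comes from a (5R)-5-[(Z)-alkenyl] γ-lactol and an N-[(Z)-alkenyl]hydroxylamine. The lactol comes from iBu2AlH reduction of the lactone made by Z-selective Wittig reaction of (R)-5-oxotetrahydrofuran-2-carbaldehyde (D-glutamic acid series).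
- The hydroxylamine comes from NH2OH and a Z-chloroalkene, made by semi-hydrogenation of the alkyne from 5-chloropent-1-yne.
- Both pyridyl chains (the phosphonium salt and the alkyne partner) come from 3-(9-bromononyl)pyridine, made from 3-picoline and 1,8-dibromooctane.

Assumption: (5R)-5-(hydroxymethyl)dihydrofuran-2(3H)-one, the lactone made in bulk from D-glutamic acid, is taken as a purchasable enantiopure starting material.

**Route**

Step 1
Reactants: 1 3-picoline; 2 1,8-dibromooctane
Product: 4 3-(9-bromononyl)pyridine, via pyridin-3-ylmethyllithium 3 (not isolated)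
Conditions: LiN(iPr)2, THF, −78 °C; then cannulated into 2 (4 equiv), −78 °C → rt
Reagents that add atoms: LiN(iPr)2, [Li]N(C(C)C)C(C)C (its lithium stays only in 3, none in 4)
Why: Lateral lithiation of 3-picoline followed by SN2 alkylation on one end of the dibromide; excess dibromide and inverse addition suppress double alkylation.

Step 2
Reactants: 4 3-(9-bromononyl)pyridine; 5 triphenylphosphine
Product: 6 [9-(pyridin-3-yl)nonyl]triphenylphosphonium bromide
Conditions: PPh3 (3 equiv), MeCN, 80 °C, 36 h; triturate with Et2O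
Reagents that add atoms: none
Why: SN2 quaternisation in which the more nucleophilic phosphine, used in excess, outruns self-alkylation of the pyridine nitrogen.

Step 3
Reactants: 7 5-chloropent-1-yne; 4 3-(9-bromononyl)pyridine
Product: 9 3-(14-chlorotetradec-10-yn-1-yl)pyridine, via lithium 5-chloropentynide 8 (not isolated)
Conditions: n-BuLi (1.2 equiv on 1.3 equiv 7), THF, −78 → −20 °C; then 4, DMPU, −20 °C → rt
Reagents that add atoms: n-BuLi, [Li]CCCC (its lithium stays only in 8, none in 9)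
Why: Acetylide alkylation (SN2) in which the primary bromide is displaced while the primary chloride of the alkyne partner is left alone.

Step 4
Reactants: 9 3-(14-chlorotetradec-10-yn-1-yl)pyridine
Product: 10 3-[(10Z)-14-chlorotetradec-10-en-1-yl]pyridine
Conditions: H2 (1 atm), Pd/CaCO3 poisoned with Pb(OAc)2, quinoline, EtOAc, rt
Reagents that add atoms: none
Why: Lindlar semi-hydrogenation delivers both hydrogens to one face of the alkyne and stops at the Z-alkene; the alkyl chloride and pyridine ring are untouched.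

Step 5
Reactants: 10 3-[(10Z)-14-chlorotetradec-10-en-1-yl]pyridine
Product: 11 N-[(4Z)-14-(pyridin-3-yl)tetradec-4-en-1-yl]hydroxylamine
Conditions: NH2OH (50% aq., 25 equiv), NaI (0.3 equiv), DMSO/EtOH, 45 °C; used at once
Reagents that add atoms: hydroxylamine, NO
Why: Iodide-catalysed SN2 N-alkylation of hydroxylamine, where the large excess prevents dialkylation and the temperature is kept below 50 °C so that reverse-Cope cyclisation onto the Z-alkene stays slow.

Step 6
Reactants: 12 (5R)-5-(hydroxymethyl)dihydrofuran-2(3H)-one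
Product: 13 (2R)-5-oxotetrahydrofuran-2-carbaldehyde
Conditions: Dess–Martin periodinane, CH2Cl2, 0 °C → rt; filtered and used crude
Reagents that add atoms: none
Why: Dess–Martin oxidation of the primary alcohol under near-neutral conditions gives the aldehyde without epimerising the adjacent oxygen-bearing stereocenter.

Step 7
Reactants: 6 [9-(pyridin-3-yl)nonyl]triphenylphosphonium bromide; 13 (2R)-5-oxotetrahydrofuran-2-carbaldehyde
Product: 15 (5R)-5-[(1Z)-10-(pyridin-3-yl)dec-1-en-1-yl]dihydrofuran-2(3H)-one, via phosphonium ylide 14 (not isolated)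
Conditions: KN(SiMe3)2, THF, −78 → 0 °C; then 13, −78 °C → rt
Reagents that add atoms: none
Why: Wittig olefination with a salt-free non-stabilised ylide under kinetic control gives the Z-alkene; the aldehyde reacts far faster than the lactone and the bought stereocenter is not touched.

Step 8
Reactants: 15 (5R)-5-[(1Z)-10-(pyridin-3-yl)dec-1-en-1-yl]dihydrofuran-2(3H)-one
Product: 16 (5R)-5-[(1Z)-10-(pyridin-3-yl)dec-1-en-1-yl]tetrahydrofuran-2-ol
Conditions: iBu2AlH (2.2 equiv), CH2Cl2, −78 °C; aq. potassium sodium tartrate work-up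
Reagents that add atoms: none
Why: Half-reduction of the lactone stops at the lactol because the tetrahedral aluminate is stable at −78 °C; the second equivalent covers coordination to the pyridine.

Step 9
Reactants: 16 (5R)-5-[(1Z)-10-(pyridin-3-yl)dec-1-en-1-yl]tetrahydrofuran-2-ol; 11 N-[(4Z)-14-(pyridin-3-yl)tetradec-4-en-1-yl]hydroxylamine
Product: 18 (3S,3aR,4R,6aR)-3-[8-(pyridin-3-yl)octyl]-1-[(4Z)-14-(pyridin-3-yl)tetradec-4-en-1-yl]hexahydro-1H-cyclopenta[c][1,2]oxazol-4-ol, via hydroxy nitrone 17 (not isolated)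
Conditions: MgSO4, toluene, rt, 2 h; then 100 °C, 12 h
Reagents that add atoms: none
Why: Condensation of the lactol (through its open hydroxy-aldehyde form) with the hydroxylamine gives the nitrone, which undergoes a concerted suprafacial intramolecular nitrone–alkene [3+2] cycloaddition forming both rings at once: the three-carbon tether enforces the cis fusion (C3a/C6a), the Z geometry places the octyl chain at C3 cis to C4, and the bought (R)-carbinol selects the alkene face because 1,3-allylic strain keeps the allylic hydrogen in the alkene plane and the hydroxyl away from the forming C3a–C6a bond, leaving the hydroxyl trans to C3.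

Step 10
Reactants: 18 (3S,3aR,4R,6aR)-3-[8-(pyridin-3-yl)octyl]-1-[(4Z)-14-(pyridin-3-yl)tetradec-4-en-1-yl]hexahydro-1H-cyclopenta[c][1,2]oxazol-4-ol
Product: 19 O-{(3S,3aR,4R,6aR)-3-[8-(pyridin-3-yl)octyl]-1-[(4Z)-14-(pyridin-3-yl)tetradec-4-en-1-yl]hexahydro-1H-cyclopenta[c][1,2]oxazol-4-yl} 1H-imidazole-1-carbothioate
Conditions: 1,1'-thiocarbonyldiimidazole (2.5 equiv), DMAP (cat.), ClCH2CH2Cl, 60 °C
Reagents that add atoms: 1,1'-thiocarbonyldiimidazole, S=C(n1ccnc1)n1ccnc1
Why: Thioacylation (acyl transfer) of the exposed convex-face secondary alcohol with a neutral reagent that cannot alkylate the pyridines; no stereocenter is touched.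

Step 11
Reactants: 19 O-{(3S,3aR,4R,6aR)-3-[8-(pyridin-3-yl)octyl]-1-[(4Z)-14-(pyridin-3-yl)tetradec-4-en-1-yl]hexahydro-1H-cyclopenta[c][1,2]oxazol-4-yl} 1H-imidazole-1-carbothioate
Product: 20 (3S,3aS,6aR)-3-[8-(pyridin-3-yl)octyl]-1-[(4Z)-14-(pyridin-3-yl)tetradec-4-en-1-yl]hexahydro-1H-cyclopenta[c][1,2]oxazole
Conditions: Bu3SnH (2 equiv), AIBN (cat.), toluene, 100 °C
Reagents that add atoms: none
Why: Barton–McCombie radical deoxygenation turns C4 into CH2 by stannyl radical addition to C=S, β-scission and hydrogen transfer, leaving C3, C3a, C6a, the N–O bond and the Z-alkene alone (the 3a label changes from R to S only through CIP priorities).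

**Compound list**
1 | 3-picoline (3-methylpyridine) | Cc1cccnc1 | starting material
2 | 1,8-dibromooctane | BrCCCCCCCCBr | starting material
3 | pyridin-3-ylmethyllithium | [Li]Cc1cccnc1 | intermediate
4 | 3-(9-bromononyl)pyridine | BrCCCCCCCCCc1cccnc1 | intermediate
5 | triphenylphosphine | c1ccc(cc1)P(c1ccccc1)c1ccccc1 | starting material
6 | [9-(pyridin-3-yl)nonyl]triphenylphosphonium bromide | [Br-].c1ccc(cc1)[P+](CCCCCCCCCc1cccnc1)(c1ccccc1)c1ccccc1 | intermediate
7 | 5-chloropent-1-yne | ClCCCC#C | starting material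
8 | lithium 5-chloropent-1-yn-1-ide | [Li]C#CCCCCl | intermediate
9 | 3-(14-chlorotetradec-10-yn-1-yl)pyridine | ClCCCC#CCCCCCCCCCc1cccnc1 | intermediate
10 | 3-[(10Z)-14-chlorotetradec-10-en-1-yl]pyridine | ClCCC/C=C\CCCCCCCCCc1cccnc1 | intermediate
11 | N-[(4Z)-14-(pyridin-3-yl)tetradec-4-en-1-yl]hydroxylamine | ONCCC/C=C\CCCCCCCCCc1cccnc1 | intermediate
12 | (5R)-5-(hydroxymethyl)dihydrofuran-2(3H)-one | O=C1CC[C@H](CO)O1 | starting material
13 | (2R)-5-oxotetrahydrofuran-2-carbaldehyde | O=C1CC[C@H](C=O)O1 | intermediate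
14 | triphenyl[9-(pyridin-3-yl)nonylidene]phosphorane (ylide) | c1ccc(cc1)P(=CCCCCCCCCc1cccnc1)(c1ccccc1)c1ccccc1 | intermediate
15 | (5R)-5-[(1Z)-10-(pyridin-3-yl)dec-1-en-1-yl]dihydrofuran-2(3H)-one | O=C1CC[C@H](/C=C\CCCCCCCCc2cccnc2)O1 | intermediate
16 | (5R)-5-[(1Z)-10-(pyridin-3-yl)dec-1-en-1-yl]tetrahydrofuran-2-ol (both anomers) | OC1CC[C@H](/C=C\CCCCCCCCc2cccnc2)O1 | intermediate
17 | (Z)-nitrone of (4R,5Z)-4-hydroxy-14-(pyridin-3-yl)tetradec-5-enal with N-[(4Z)-14-(pyridin-3-yl)tetradec-4-en-1-yl]hydroxylamine | [O-]/[N+](CCC/C=C\CCCCCCCCCc1cccnc1)=C\CC[C@@H](O)/C=C\CCCCCCCCc1cccnc1 | intermediate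
18 | (3S,3aR,4R,6aR)-3-[8-(pyridin-3-yl)octyl]-1-[(4Z)-14-(pyridin-3-yl)tetradec-4-en-1-yl]hexahydro-1H-cyclopenta[c][1,2]oxazol-4-ol (H3, H3a, H6a all cis; OH cis to H3a) | C(=C/CCCN1O[C@@H](CCCCCCCCc2cccnc2)[C@H]2[C@H](O)CC[C@H]21)/CCCCCCCCCc1cccnc1 | intermediate
19 | O-imidazol-1-ylthiocarbonyl derivative of 18 at C4 | C(=C/CCCN1O[C@@H](CCCCCCCCc2cccnc2)[C@H]2[C@H](OC(=S)n3ccnc3)CC[C@H]21)/CCCCCCCCCc1cccnc1 | intermediate
20 | (3S,3aS,6aR)-3-[8-(pyridin-3-yl)octyl]-1-[(4Z)-14-(pyridin-3-yl)tetradec-4-en-1-yl]hexahydro-1H-cyclopenta[c][1,2]oxazole (CNP0223755.1) | C(=C/CCCN1O[C@@H](CCCCCCCCc2cccnc2)[C@H]2CCC[C@H]21)/CCCCCCCCCc1cccnc1 | target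

**Totals**
Total step count: 11.
Longest linear sequence: 7 steps (1 → 3 → 4 → 5 → 9 → 10 → 11; the branch 1 → 2 → 7 → 8 → 9 → 10 → 11 is equally long).

**Steps most likely to fail, with fallbacks**

Step 5 (direct N-alkylation of hydroxylamine). The chloride is sluggish, dialkylation is possible, and the product can cyclise by reverse-Cope reaction. The fallback sets out from 10 and comes back at 11. Compound 10 is alkylated with the protected nucleophile tert-butyl N-(tert-butoxycarbonyloxy)carbamate (K2CO3, NaI, DMF, 50 °C) to give tert-butyl N-[(tert-butoxycarbonyl)oxy]-N-[(4Z)-14-(pyridin-3-yl)tetradec-4-en-1-yl]carbamate F1. Both carbamate groups are then removed with CF3CO2H in CH2Cl2 at 0 °C, and neutralisation with NaHCO3 releases 11 at low temperature.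

Step 9 (nitrone formation from the lactol and cycloaddition). The free hydroxyl can hold the material as a cyclic N-hydroxy aminal, which invites reverse-Cope cyclisation onto the N-side alkene and may erode face selectivity. The fallback sets out from 15 and comes back at 18, using an open-chain, O-protected aldehyde instead of the lactol. Lactone 15 is opened with MeNH(OMe)·HCl/AlMe3 to (4R,5Z)-4-hydroxy-N-methoxy-N-methyl-14-(pyridin-3-yl)tetradec-5-enamide F2. This is silylated (tert-butyldimethylsilyl chloride, imidazole, DMF) to (4R,5Z)-4-(tert-butyldimethylsilyloxy)-N-methoxy-N-methyl-14-(pyridin-3-yl)tetradec-5-enamide F3 and reduced with iBu2AlH at −78 °C to (4R,5Z)-4-(tert-butyldimethylsilyloxy)-14-(pyridin-3-yl)tetradec-5-enal F4. Condensation with 11 gives the O-silylated nitrone F5, which on heating in toluene cyclises under the same 1,3-allylic strain control to the 4-O-silyl cycloadduct (3S,3aS,4R,6aR)-4-(tert-butyldimethylsilyloxy)-3-[8-(pyridin-3-yl)octyl]-1-[(4Z)-14-(pyridin-3-yl)tetradec-4-en-1-yl]hexahydro-1H-cyclopenta[c][1,2]oxazole F6. Bu4NF in THF then gives 18.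

Step 11 (radical deoxygenation). Stannyl radicals could isomerise the Z-alkene or attack the N–O bond. The fallback sets out from 18 and comes back at 20 by a polar carbonyl route instead of a radical one. Alcohol 18 is oxidised with Dess–Martin periodinane to the ketone (3S,3aS,6aR)-3-[8-(pyridin-3-yl)octyl]-1-[(4Z)-14-(pyridin-3-yl)tetradec-4-en-1-yl]hexahydro-4H-cyclopenta[c][1,2]oxazol-4-one F7; the cis fusion is thermodynamically locked, so C3a cannot scramble. Condensation with p-toluenesulfonyl hydrazide in EtOH gives the tosylhydrazone F8. Reduction with catecholborane in CHCl3 at 0 °C followed by NaOAc and warming expels sulfinate and dinitrogen and gives 20.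

**Further compounds**
F1 | step 5 | tert-butyl N-[(tert-butoxycarbonyl)oxy]-N-[(4Z)-14-(pyridin-3-yl)tetradec-4-en-1-yl]carbamate | CC(C)(C)OC(=O)ON(CCC/C=C\CCCCCCCCCc1cccnc1)C(=O)OC(C)(C)C
F2 | step 9 | (4R,5Z)-4-hydroxy-N-methoxy-N-methyl-14-(pyridin-3-yl)tetradec-5-enamide | CON(C)C(=O)CC[C@@H](O)/C=C\CCCCCCCCc1cccnc1
F3 | step 9 | (4R,5Z)-4-(tert-butyldimethylsilyloxy)-N-methoxy-N-methyl-14-(pyridin-3-yl)tetradec-5-enamide | CON(C)C(=O)CC[C@@H](O[Si](C)(C)C(C)(C)C)/C=C\CCCCCCCCc1cccnc1
F4 | step 9 | (4R,5Z)-4-(tert-butyldimethylsilyloxy)-14-(pyridin-3-yl)tetradec-5-enal | O=CCC[C@@H](O[Si](C)(C)C(C)(C)C)/C=C\CCCCCCCCc1cccnc1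
F5 | step 9 | (Z)-nitrone of F4 with N-[(4Z)-14-(pyridin-3-yl)tetradec-4-en-1-yl]hydroxylamine | [O-]/[N+](CCC/C=C\CCCCCCCCCc1cccnc1)=C\CC[C@@H](O[Si](C)(C)C(C)(C)C)/C=C\CCCCCCCCc1cccnc1
F6 | step 9 | (3S,3aS,4R,6aR)-4-(tert-butyldimethylsilyloxy)-3-[8-(pyridin-3-yl)octyl]-1-[(4Z)-14-(pyridin-3-yl)tetradec-4-en-1-yl]hexahydro-1H-cyclopenta[c][1,2]oxazole | C(=C/CCCN1O[C@@H](CCCCCCCCc2cccnc2)[C@H]2[C@H](O[Si](C)(C)C(C)(C)C)CC[C@H]21)/CCCCCCCCCc1cccnc1
F7 | step 11 | (3S,3aS,6aR)-3-[8-(pyridin-3-yl)octyl]-1-[(4Z)-14-(pyridin-3-yl)tetradec-4-en-1-yl]hexahydro-4H-cyclopenta[c][1,2]oxazol-4-one | C(=C/CCCN1O[C@@H](CCCCCCCCc2cccnc2)[C@H]2C(=O)CC[C@H]21)/CCCCCCCCCc1cccnc1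
F8 | step 11 | p-toluenesulfonylhydrazone of F7, (3S,3aR,6aR) | C(=C/CCCN1O[C@@H](CCCCCCCCc2cccnc2)[C@H]2C(=NNS(=O)(=O)c3ccc(C)cc3)CC[C@H]21)/CCCCCCCCCc1cccnc1
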